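Remark: the SMILES has no stereocentre and no stereogenic double bond. Compound 16 is achiral, so the demand for a single enantiomer is met by constitution alone and no step has to control configuration.

## The problem

Compound 16 is a flavone. Ring A (C4a, C5–C8, C8a) is fused to the pyranone ring C (O1, C2, C3, C4), and ring B, a 2,4-dihydroxyphenyl group, sits on C2. The difficulty is site selectivity and chemoselectivity on a flat, crowded core, because ring C is fully substituted and ring A keeps only H8. Ring A is a phloroglucinol whose three oxygens must end up different: O1 in the ring, O5 free and hydrogen-bonded to C4=O, and O7 methylated. Its carbons C6 and C8 respond alike to electrophiles, yet only C6 carries carbon. The two C5 chains share one skeleton at different oxidation levels (prenyl on C3, 3-methyl-2-oxobutyl on C6), so a late oxidation of a 6-prenyl group would have to tell two nearly identical trisubstituted alkenes apart. Several groups are fragile: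
- the prenyl alkene (strong acid, peracid, halonium sources, hydrogenation);
- the o-hydroxybenzyl ketone O5H/C6–CH2–C=O (acid closes it to a furan with loss of water);
- the 2'-OH beside the C3 chain (oxidative cyclisation);
- the pyranone (opened by hydroxide).

The feature that makes the key step possible is the array O5–C5=C6 (ring A)–CH2–C(=O)–CH(CH3)2. Read backwards through a [3,3] shift, it is the aryl ether O5–C(CH3)2–C(OX)=CH2, the enol derivative of an α-aryloxy ketone. O5 has only one open ortho carbon, C6, because the other is the ring-fusion carbon C4a. O5 also lies peri to C4=O, which can chelate a Lewis acid together with O5 and rewards release of O5–H with a strong hydrogen bond.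

## Retrosynthesis

**16 ⇒ 15 ⇒ 13.** The C6–CH2 bond is cut and the (CH3)2C terminus is reconnected to O5 with allylic transposition. Removing three silyl groups links 16 to 15.
- A cut at CH2–C(=O) would still need a one-carbon handle placed on C6 and not on C8.
- An intermolecular polar union at C6 would first need a leaving group or a metal at C6, which is the same unsolved site problem.
- The sigmatropic reading takes its regiochemistry from O5, and the chain arrives at the ketone oxidation level, so no oxidant ever meets the prenyl group.
- In 13, ring A carries only C–O bonds beyond those of a commercial arene. The pentasubstituted ring appears only in the key step.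
- The forward reaction must go to C6 only, spare the prenyl group, and deliver an enol silane that falls to fluoride together with the aryl silyl ethers.

**13 ⇒ 12.** Three O–Si bonds are cut. Compound 12 is a constitutional isomer of 16, so everything after 12 amounts to an isomerisation. The side-chain ketone has hydrogens on one α-carbon only, so one enol silane is possible. The same reagent caps the two B-ring phenols.

**12 ⇒ 10.** The O1–C2 bond and two MOM groups are cut. Cuts at C2–C1' or C4–C4a would require a preformed 3-prenylchromone or an acylation of an unsymmetrical arene. The O1–C2 cut leaves an acyclic diketone in which only one phenol is free. The forward step is a cyclodehydration, with O5 blocked by the latent chain and O2' blocked by MOM at the moment of closure.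

**10 ⇒ 8 + 9.** The C3–CH2 bond is cut. In the open diketone 8, the future C3 is the most acidic carbon of the molecule and is alkylated under carbonate conditions. On a closed flavone, the same bond would need C3 metalation or halogenation, neither compatible with the methyl ketone and the electron-rich ring A.

**8 ⇒ 7 ⇒ 3 + 6.** The bond between the future C3 and C2 is cut and traced to the aryl ester 7. An intermolecular Claisen condensation could not distinguish the two methyl ketones of 3. The intramolecular acyl transfer can, because only the aryl ketone enolate reaches the ester. Compound 7 comes from phenol 3 and acid 6 by esterification.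

**3 ⇒ 1 + 2.** The O–C(CH3)2 bond is cut. Compound 1 is C2v-symmetric and already carries the O7 methyl group. One alkylation desymmetrises it: the alkylated oxygen becomes O5 and the other becomes O1. The ether serves as the O5 protecting group and as the stored C6 chain. Both partners are commercial.

**6 ⇒ 5 ⇒ 4.** Two O–CH2 bonds and the ester are cut, that is, routine protection and saponification of commercial 4.

## Roads not taken

Alternative 1: the most obvious route. Ring C is cut with the finished C6 chain already on the acetophenone A1, followed by aroylation, Baker–Venkataraman rearrangement and cyclodehydration.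
- A1 has two non-equivalent ortho hydroxyls, and both can close. The 8-substituted isomer A2 would accompany the wanted framework unless a further protecting group is placed selectively.
- The acid that closes the pyranone also dehydrates the o-hydroxybenzyl ketone onto its own carbonyl.
- A1 itself requires a C-alkylation of a phloroacetophenone nucleus, with C/O and mono/di selectivity problems.
- The chosen plan avoids all three because the chain itself blocks O5 until the ring is closed.

Alternative 2: the C6–CH2 bond is cut in the polar sense, with Pd-catalysed α-arylation of 3-methylbutan-2-one by the 6-iodoflavone A3.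
- The iodination must choose C6 over C8 and over the prenyl alkene.
- The C–I bond is flanked by two oxygen substituents.
- The enolate base threatens the aryl silyl ethers and the pyranone.
- Two steps and a halogen are spent on a bond that the chosen plan makes by isomerisation, with the site fixed by the O5 tether.

Alternative 3: the biomimetic route. The side-chain carbonyl is traced to an alkene: the 3,6-diprenylflavone A4 is epoxidised at the C6 chain to A5, and a Meinwald rearrangement (1,2-hydride shift to the tertiary cation) gives the isopropyl ketone.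
- The two trisubstituted alkenes of A4 are electronically and sterically almost the same, so the epoxidation has no handle for selectivity.
- In A5 the neighbouring O5–H can open the epoxide by 5-exo or 6-endo attack faster than hydride migrates.
- The Lewis acid of the rearrangement also meets the remaining prenyl group.
- The chosen plan never has two alkenes to distinguish.

Key step: step 9

## Steps

Step 1
Reactants: 1 1-(2,6-dihydroxy-4-methoxyphenyl)ethan-1-one; 2 3-bromo-3-methylbutan-2-one
Product: 3 3-(2-acetyl-3-hydroxy-5-methoxyphenoxy)-3-methylbutan-2-one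
Conditions: K2CO3 (1.2 equiv), 2 (1.05 equiv), DMF, 50 °C
Reagents that add atoms: none
Why: Williamson-type O-alkylation of a phenoxide by a tertiary α-bromo ketone, assisted by the adjacent carbonyl as in the alkylation of phenols with 2-bromoisobutyrates. Compound 1 is symmetric, so either hydroxyl gives the same ether, and the remaining hydroxyl is then locked in a hydrogen bond to the acetyl group, which holds back a second alkylation.

Step 2
Reactants: 4 methyl 2,4-dihydroxybenzoate
Product: 5 methyl 2,4-bis(methoxymethoxy)benzoate
Conditions: NaH (2.5 equiv), MOMCl (2.5 equiv), DMF, 0 °C → rt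
Reagents that add atoms: chloromethyl methyl ether, COCCl
Why: Williamson-type formation of two aryl MOM ethers; NaH is used because the 2-OH is hydrogen-bonded to the ester. MOM survives every basic step and is released in step 7.

Step 3
Reactants: 5 methyl 2,4-bis(methoxymethoxy)benzoate
Product: 6 2,4-bis(methoxymethoxy)benzoic acid
Conditions: LiOH, THF/MeOH/H2O, 50 °C; then cold dilute HCl to pH 4
Reagents that add atoms: lithium hydroxide, [Li+].[OH-]
Why: Saponification of a methyl benzoate. The MOM acetals are inert to base and tolerate the brief, cold, weakly acidic work-up.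

Step 4
Reactants: 3 3-(2-acetyl-3-hydroxy-5-methoxyphenoxy)-3-methylbutan-2-one; 6 2,4-bis(methoxymethoxy)benzoic acid
Product: 7 2-acetyl-5-methoxy-3-[(2-methyl-3-oxobutan-2-yl)oxy]phenyl 2,4-bis(methoxymethoxy)benzoate
Conditions: DCC, DMAP (cat.), CH2Cl2, rt
Reagents that add atoms: none
Why: Steglich esterification. The acylpyridinium species acylates the single free, chelated phenol under neutral conditions that spare the MOM groups and both ketones.

Step 5
Reactants: 7 2-acetyl-5-methoxy-3-[(2-methyl-3-oxobutan-2-yl)oxy]phenyl 2,4-bis(methoxymethoxy)benzoate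
Product: 8 1-[2,4-bis(methoxymethoxy)phenyl]-3-{2-hydroxy-4-methoxy-6-[(2-methyl-3-oxobutan-2-yl)oxy]phenyl}propane-1,3-dione
Conditions: LiHMDS (3.5 equiv), THF, −78 → 0 °C; AcOH quench
Reagents that add atoms: none
Why: Baker–Venkataraman O→C acyl migration. Excess base turns both methyl ketones into lithium enolates, which masks the side-chain carbonyl against aldol attack. Only the aryl ketone enolate reaches the ester carbonyl through a six-membered transition state, and formation of the diketonate makes the transfer irreversible.

Step 6
Reactants: 8 the 1,3-diketone of step 5; 9 1-bromo-3-methylbut-2-ene (prenyl bromide)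
Product: 10 1-[2,4-bis(methoxymethoxy)phenyl]-3-{2-hydroxy-4-methoxy-6-[(2-methyl-3-oxobutan-2-yl)oxy]phenyl}-2-(3-methylbut-2-en-1-yl)propane-1,3-dione (racemic at the labile C2)
Conditions: K2CO3 (1.5 equiv), 9 (1.1 equiv), acetone, 40 °C
Reagents that add atoms: none
Why: C-alkylation of a 1,3-diketone at its most acidic carbon with a soft allylic bromide, under carbonate conditions that do not enolise the isolated methyl ketone. The new stereocentre is labile and vanishes in step 7, and any early ring closure at this stage converges on the same product in step 7.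

Step 7
Reactants: 10 the C-prenylated 1,3-diketone of step 6
Product: 12 2-(2,4-dihydroxyphenyl)-7-methoxy-5-[(2-methyl-3-oxobutan-2-yl)oxy]-3-(3-methylbut-2-en-1-yl)-4H-chromen-4-one, via bis-MOM flavone 11 (not isolated)
Conditions: conc. HCl (cat.), MeOH, rt → 50 °C
Reagents that add atoms: none
Why: Acid-catalysed cyclodehydration of an o-hydroxyaryl 1,3-diketone (hemiketal, then loss of water through an aryl-stabilised oxocarbenium ion), followed by acetal exchange of the MOM ethers with methanol. At closure the A-ring phenol is the only free hydroxyl (O2' still MOM, O5 blocked), so only the wanted pyranone can form. The tertiary ether resists acid because its ionisation would place a cation next to a carbonyl, and the only acidic step of the route falls before the o-hydroxybenzyl ketone exists.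

Step 8
Reactants: 12 the 5-O-(2-methyl-3-oxobutan-2-yl) flavone of step 7
Product: 13 2-[2,4-bis(tert-butyldimethylsilyloxy)phenyl]-5-{[3-(tert-butyldimethylsilyloxy)-2-methylbut-3-en-2-yl]oxy}-7-methoxy-3-(3-methylbut-2-en-1-yl)-4H-chromen-4-one
Conditions: TBSOTf (4 equiv), Et3N (6 equiv), CH2Cl2, 0 °C → rt
Reagents that add atoms: tert-butyldimethylsilyl trifluoromethanesulfonate, CC(C)(C)[Si](C)(C)OS(=O)(=O)C(F)(F)F
Why: Silyl triflate/amine silylation of two phenols and soft enolisation of the methyl ketone in one operation. The ketone has α-hydrogens only on its CH3 group (the other α-carbon is quaternary), so a single enol silane is possible.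

Step 9
Reactants: 13 the tris-silyl 2-silyloxyallyl aryl ether of step 8
Product: 15 2-[2,4-bis(tert-butyldimethylsilyloxy)phenyl]-6-[2-(tert-butyldimethylsilyloxy)-3-methylbut-2-en-1-yl]-5-hydroxy-7-methoxy-3-(3-methylbut-2-en-1-yl)-4H-chromen-4-one, via C6-dienone 14 (not isolated)
Conditions: Eu(fod)3 (10 mol %), PhMe, 80–110 °C
Reagents that add atoms: none
Why: Proposed new method: the unit O5–C(CH3)2–C(OTBS)=CH2 and the C5=C6 bond of ring A form the six-atom array of an aromatic Claisen rearrangement; a suprafacial [3,3] shift breaks O5–C(CH3)2, joins the unsubstituted CH2 terminus to C6 and gives dienone 14, which enolises to the chelated phenol 15. The closest known reaction type is the thermal or Eu(fod)3-catalysed aromatic Claisen rearrangement of prenyl and 1,1-dimethylallyl aryl ethers, 5-O-ethers of flavonoids included; what has not been shown is the same shift with a silyloxy group on the central allyl carbon. That donor sits on the node of the allyl fragment and should retard rather than help the shift, which is offset by the tertiary C–O bond, the peri strain between the 5-O-alkyl group and C4=O, chelation of the Lewis acid by O4 and O5, and the hydrogen bond gained in 15. Site selectivity: of the two ortho carbons of O5, C4a is quaternary, so only C6 can accept the chain; C8 could be reached only by a further Cope shift of 14, which would have to form a C8–C(CH3)2 bond and compete with fast enolisation. Chemoselectivity: the 3-prenyl group belongs to no allyl aryl ether or 1,5-diene array, and the aryl silyl ethers are inert. No ring is closed and no lasting stereocentre is formed, since C6 of 14 becomes planar again on enolisation. A silyl shift from the enol oxygen to O5 would be harmless, because step 10 removes every silyl group.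

Step 10
Reactants: 15 the rearranged tris-silyl compound of step 9
Product: 16 2-(2,4-dihydroxyphenyl)-5-hydroxy-7-methoxy-3-(3-methylbut-2-en-1-yl)-6-(3-methyl-2-oxobutyl)-4H-chromen-4-one (target)
Conditions: TBAF (3.5 equiv), AcOH (3.5 equiv), THF, 0 °C → rt
Reagents that add atoms: none
Why: Fluoride cleavage of two aryl silyl ethers and of the enol silane, whose protonation gives the isopropyl ketone. The acetic acid buffer keeps the medium near neutral, so nothing dehydrates the o-hydroxybenzyl ketone onto O5, adds to the prenyl group or opens the pyranone.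

## Compound list

1 | 1-(2,6-dihydroxy-4-methoxyphenyl)ethan-1-one | CC(=O)c1c(O)cc(OC)cc1O | starting material
2 | 3-bromo-3-methylbutan-2-one | CC(=O)C(C)(C)Br | starting material
3 | 3-(2-acetyl-3-hydroxy-5-methoxyphenoxy)-3-methylbutan-2-one | CC(=O)c1c(O)cc(OC)cc1OC(C)(C)C(C)=O | intermediate
4 | methyl 2,4-dihydroxybenzoate | COC(=O)c1ccc(O)cc1O | starting material
5 | methyl 2,4-bis(methoxymethoxy)benzoate | COCOc1ccc(C(=O)OC)c(OCOC)c1 | intermediate
6 | 2,4-bis(methoxymethoxy)benzoic acid | COCOc1ccc(C(=O)O)c(OCOC)c1 | intermediate
7 | 2-acetyl-5-methoxy-3-[(2-methyl-3-oxobutan-2-yl)oxy]phenyl 2,4-bis(methoxymethoxy)benzoate | CC(=O)c1c(OC(=O)c2ccc(OCOC)cc2OCOC)cc(OC)cc1OC(C)(C)C(C)=O | intermediate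
8 | 1-[2,4-bis(methoxymethoxy)phenyl]-3-{2-hydroxy-4-methoxy-6-[(2-methyl-3-oxobutan-2-yl)oxy]phenyl}propane-1,3-dione | COCOc1ccc(C(=O)CC(=O)c2c(O)cc(OC)cc2OC(C)(C)C(C)=O)c(OCOC)c1 | intermediate
9 | 1-bromo-3-methylbut-2-ene | CC(C)=CCBr | starting material
10 | 2-(3-methylbut-2-en-1-yl) derivative of 8 (racemic, labile) | COCOc1ccc(C(=O)C(CC=C(C)C)C(=O)c2c(O)cc(OC)cc2OC(C)(C)C(C)=O)c(OCOC)c1 | intermediate
11 | 2-[2,4-bis(methoxymethoxy)phenyl]-7-methoxy-5-[(2-methyl-3-oxobutan-2-yl)oxy]-3-(3-methylbut-2-en-1-yl)-4H-chromen-4-one | COCOc1ccc(-c2oc3cc(OC)cc(OC(C)(C)C(C)=O)c3c(=O)c2CC=C(C)C)c(OCOC)c1 | intermediate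
12 | 2-(2,4-dihydroxyphenyl)-7-methoxy-5-[(2-methyl-3-oxobutan-2-yl)oxy]-3-(3-methylbut-2-en-1-yl)-4H-chromen-4-one | Oc1ccc(-c2oc3cc(OC)cc(OC(C)(C)C(C)=O)c3c(=O)c2CC=C(C)C)c(O)c1 | intermediate
13 | 2-[2,4-bis(TBSO)phenyl]-5-{[3-(TBSO)-2-methylbut-3-en-2-yl]oxy}-7-methoxy-3-(3-methylbut-2-en-1-yl)-4H-chromen-4-one | CC(C)(C)[Si](C)(C)Oc1ccc(-c2oc3cc(OC)cc(OC(C)(C)C(=C)O[Si](C)(C)C(C)(C)C)c3c(=O)c2CC=C(C)C)c(O[Si](C)(C)C(C)(C)C)c1 | intermediate
14 | 2-[2,4-bis(TBSO)phenyl]-6-[2-(TBSO)-3-methylbut-2-en-1-yl]-7-methoxy-3-(3-methylbut-2-en-1-yl)-4H-chromene-4,5(6H)-dione (racemic, transient) | COC1=CC2=C(C(=O)C1CC(O[Si](C)(C)C(C)(C)C)=C(C)C)C(=O)C(CC=C(C)C)=C(O2)c1ccc(O[Si](C)(C)C(C)(C)C)cc1O[Si](C)(C)C(C)(C)C | intermediate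
15 | 2-[2,4-bis(TBSO)phenyl]-6-[2-(TBSO)-3-methylbut-2-en-1-yl]-5-hydroxy-7-methoxy-3-(3-methylbut-2-en-1-yl)-4H-chromen-4-one | COc1cc2oc(-c3ccc(O[Si](C)(C)C(C)(C)C)cc3O[Si](C)(C)C(C)(C)C)c(CC=C(C)C)c(=O)c2c(O)c1CC(O[Si](C)(C)C(C)(C)C)=C(C)C | intermediate
16 | 2-(2,4-dihydroxyphenyl)-5-hydroxy-7-methoxy-3-(3-methylbut-2-en-1-yl)-6-(3-methyl-2-oxobutyl)-4H-chromen-4-one | COc1cc2oc(-c3ccc(O)cc3O)c(CC=C(C)C)c(=O)c2c(O)c1CC(=O)C(C)C | target

## Step count and risks

Total step count: 10. Longest linear sequence: 9 steps (4 → 5 → 6 → 7 → 8 → 10 → 12 → 13 → 15 → 16). The branch from 1 joins at step 4.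

**Step 9 (key step, proposed new method).**
- Heterolysis of the tertiary O5–C bond may be followed by proton loss, so the chain is eliminated instead of being delivered to C6.
- The shift may be too slow because of the central oxygen substituent.
- The Lewis acid or adventitious water may cleave the enol silane before rearrangement.
- Fallback, using known reaction types only: the O5 tether is kept, but the concerted shift is replaced by ring closure followed by ring opening.
  - It sets out from 12. Silylation of the two B-ring phenols (TBSCl, imidazole, DMF) gives the bis-silyl ether ketone F1.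
  - Detrifluoroacetylative diazo transfer (LiHMDS, CF3CO2CH2CF3, −78 °C; then MsN3, Et3N, aqueous MeCN) passes through the trifluoroacetyl ketone F2 to the diazoketone F3.
  - Rh2(OAc)4-catalysed intramolecular aromatic substitution of the aryloxy diazoketone closes the fused 2,2-dimethylchroman-3-one F4 at C6.
  - SmI2 (THF/MeOH, −78 °C) cleaves the α-aryloxy C–O bond and gives the ring-opened bis-silyl ketone F5.
  - The conditions of step 10 bring F5 back to the route at 16.

**Step 1.**
- Substitution at the tertiary carbon may be slow, so loss of HBr from 2 could compete.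
- Enolisation of 2 could lead to Favorskii-type cine substitution that places the phenoxide on the CH2 terminus.
- Double alkylation could also occur.
- Fallback: it sets out from 1. Copper-catalysed O-alkylation with 3-chloro-3-methylbut-1-yne (CuCl2 cat., DBU, MeCN, 0 °C) gives the 1,1-dimethylpropargyl ether F6. Hg(II)-catalysed Markovnikov hydration of the terminal alkyne, done before any prenyl group is present, returns to the route at 3.

**Step 5.**
- The side-chain methyl ketone may take part in enolate chemistry of its own: intramolecular aldol reaction with the acetyl group, or expulsion of aryloxide from its α'-enolate.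
- The acyl transfer may stay incomplete.
- Fallback: it sets out from 3.
  - Selective ketalisation of the aliphatic ketone (ethylene glycol, TsOH, PhH, water removal; the chelated, di-ortho-substituted aryl ketone does not react) gives the dioxolane F7.
  - Steglich esterification with 6 gives the ester F8.
  - Baker–Venkataraman rearrangement gives the diketone F9, and prenylation with 9 gives the C-prenyl diketone F10.
  - The acid of step 7, with water present, closes the ring and removes the MOM groups and the ketal together, returning to the route at 12.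

**Step 6.**
- O-alkylation of the free phenol or of the enolate oxygen could compete, as could a second C-alkylation or retro-Claisen cleavage of the 2-substituted diketone.
- Fallback: the prenyl carbon chain is installed before the diketone exists. It sets out from 1.
  - Formation of the trianion (LDA, 3.3 equiv, THF) and alkylation with 9 at the acetyl carbon gives the hexenone F11.
  - Etherification with 2 as in step 1 gives the ether F12.
  - Esterification with 6 as in step 4 gives the ester F13.
  - Baker–Venkataraman rearrangement of the secondary enolate returns to the route at 10.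

## Further compounds

F1 | step 9 | 2-[2,4-bis(TBSO)phenyl]-7-methoxy-5-[(2-methyl-3-oxobutan-2-yl)oxy]-3-(3-methylbut-2-en-1-yl)-4H-chromen-4-one | CC(C)(C)[Si](C)(C)Oc1ccc(-c2oc3cc(OC)cc(OC(C)(C)C(C)=O)c3c(=O)c2CC=C(C)C)c(O[Si](C)(C)C(C)(C)C)c1
F2 | step 9 | trifluoroacetyl ketone of F1 (5-O-C(CH3)2-C(=O)-CH2-C(=O)CF3) | CC(C)(C)[Si](C)(C)Oc1ccc(-c2oc3cc(OC)cc(OC(C)(C)C(=O)CC(=O)C(F)(F)F)c3c(=O)c2CC=C(C)C)c(O[Si](C)(C)C(C)(C)C)c1
F3 | step 9 | diazoketone of F1 (5-O-C(CH3)2-C(=O)-CH=N2) | CC(C)(C)[Si](C)(C)Oc1ccc(-c2oc3cc(OC)cc(OC(C)(C)C(=O)C=[N+]=[N-])c3c(=O)c2CC=C(C)C)c(O[Si](C)(C)C(C)(C)C)c1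
F4 | step 9 | flavone with a 2,2-dimethylchroman-3-one ring fused through O5 and C6 | COc1cc2oc(-c3ccc(O[Si](C)(C)C(C)(C)C)cc3O[Si](C)(C)C(C)(C)C)c(CC=C(C)C)c(=O)c2c2OC(C)(C)C(=O)Cc12
F5 | step 9 | 2',4'-bis-TBS ether of 16 | COc1cc2oc(-c3ccc(O[Si](C)(C)C(C)(C)C)cc3O[Si](C)(C)C(C)(C)C)c(CC=C(C)C)c(=O)c2c(O)c1CC(=O)C(C)C
F6 | step 1 | 1-{2-hydroxy-4-methoxy-6-[(2-methylbut-3-yn-2-yl)oxy]phenyl}ethan-1-one | CC(=O)c1c(O)cc(OC)cc1OC(C)(C)C#C
F7 | step 5 | 1-(2-hydroxy-4-methoxy-6-{[2-(2-methyl-1,3-dioxolan-2-yl)propan-2-yl]oxy}phenyl)ethan-1-one | CC(=O)c1c(O)cc(OC)cc1OC(C)(C)C1(C)OCCO1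
F8 | step 5 | 2,4-bis(methoxymethoxy)benzoate of F7 | CC(=O)c1c(OC(=O)c2ccc(OCOC)cc2OCOC)cc(OC)cc1OC(C)(C)C1(C)OCCO1
F9 | step 5 | dioxolane analogue of 8 | COCOc1ccc(C(=O)CC(=O)c2c(O)cc(OC)cc2OC(C)(C)C2(C)OCCO2)c(OCOC)c1
F10 | step 5 | dioxolane analogue of 10 | COCOc1ccc(C(=O)C(CC=C(C)C)C(=O)c2c(O)cc(OC)cc2OC(C)(C)C2(C)OCCO2)c(OCOC)c1
F11 | step 6 | 1-(2,6-dihydroxy-4-methoxyphenyl)-5-methylhex-4-en-1-one | CC(C)=CCCC(=O)c1c(O)cc(OC)cc1O
F12 | step 6 | 1-{2-hydroxy-4-methoxy-6-[(2-methyl-3-oxobutan-2-yl)oxy]phenyl}-5-methylhex-4-en-1-one | CC(C)=CCCC(=O)c1c(O)cc(OC)cc1OC(C)(C)C(C)=O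
F13 | step 6 | 2,4-bis(methoxymethoxy)benzoate of F12 | CC(C)=CCCC(=O)c1c(OC(=O)c2ccc(OCOC)cc2OCOC)cc(OC)cc1OC(C)(C)C(C)=O
A1 | alternative 1 | 1-[2,6-dihydroxy-4-methoxy-3-(3-methyl-2-oxobutyl)phenyl]ethan-1-one | CC(=O)c1c(O)cc(OC)c(CC(=O)C(C)C)c1O
A2 | alternative 1 | 8-(3-methyl-2-oxobutyl) isomer of 16 | COc1cc(O)c2c(=O)c(CC=C(C)C)c(-c3ccc(O)cc3O)oc2c1CC(=O)C(C)C
A3 | alternative 2 | 2-[2,4-bis(TBSO)phenyl]-5-hydroxy-6-iodo-7-methoxy-3-(3-methylbut-2-en-1-yl)-4H-chromen-4-one | COc1cc2oc(-c3ccc(O[Si](C)(C)C(C)(C)C)cc3O[Si](C)(C)C(C)(C)C)c(CC=C(C)C)c(=O)c2c(O)c1I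
A4 | alternative 3 | 2-(2,4-dihydroxyphenyl)-5-hydroxy-7-methoxy-3,6-bis(3-methylbut-2-en-1-yl)-4H-chromen-4-one | COc1cc2oc(-c3ccc(O)cc3O)c(CC=C(C)C)c(=O)c2c(O)c1CC=C(C)C
A5 | alternative 3 | 6-[(3,3-dimethyloxiran-2-yl)methyl] analogue of A4 (racemic) | COc1cc2oc(-c3ccc(O)cc3O)c(CC=C(C)C)c(=O)c2c(O)c1CC1OC1(C)C
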